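**Retrosynthetic overview**
- The target comes from a cis,cis-octaether by one global O-dealkylation. Both C2 centres relax to trans in that step and both C3 centres stay untouched.
- Key disconnection: both C2–C3 bonds are cut at once. A bis(diaryldiazomethane) undergoes two catalyst-controlled rhodium-carbene insertions into the flanking ArO–CH2–Ar C–H bonds. Dihydrofuran rings A (styryl-bearing half) and B form in the same operation, and no other ring is made in the route.
- The bis(diazo) compound comes from a bis(hydrazone), and that from a bis(N–H ketimine). The ketimines arise from two aryl-metal/nitrile additions, so no redox adjustment and no hindered ketone is needed.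
- Both resorcinol cores come from one nitrile, 4-bromo-2,6-bis(PMB-oxy)benzonitrile, made by double SNAr on 4-bromo-2,6-difluorobenzonitrile. Its bromide serves once in a Heck reaction and once in a Br–Li exchange. The two identical ortho ethers make the insertion regiochemically degenerate, and the spare ether protects the C4 phenol.

Stereochemistry read from the SMILES: (2S,3S) in both dihydrobenzofurans, both trans. PMB = 4-methoxybenzyl.

Rh2(PTAD)4 is used as the enantiomer that delivers the (3S) sense at both carbene carbons. A model insertion settles the choice.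

**Step 1**
Reactants: 1 4-bromo-2,6-difluorobenzonitrile; 2 4-methoxybenzyl alcohol (2.2 equiv)
Product: 5 4-bromo-2,6-bis[(4-methoxybenzyl)oxy]benzonitrile, via sodium 4-methoxybenzyl oxide 3 (not isolated), via fluoro monoether 4 (not isolated)
Conditions: NaH (2.3 equiv), THF, 0 °C; then 1, 0 → 65 °C
Reagents that add atoms: none
Why: Double nucleophilic aromatic substitution (SNAr), in which both fluorides sit ortho to the nitrile and leave far faster than the para bromide, so only the two C–F bonds are replaced; no stereocentre.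

**Step 2**
Reactants: 6 2,4-dimethoxybenzaldehyde
Product: 7 2,4-dimethoxystyrene
Conditions: MePPh3Br, KOtBu, THF, 0 °C → rt
Reagents that add atoms: methyltriphenylphosphonium bromide, C[P+](c1ccccc1)(c1ccccc1)c1ccccc1.[Br-]
Why: Wittig methylenation of an unhindered aromatic aldehyde with the non-stabilised ylide is reliable, and the electron-rich styrene is used fresh; no stereocentre.

**Step 3**
Reactants: 5 4-bromo-2,6-bis[(4-methoxybenzyl)oxy]benzonitrile; 7 2,4-dimethoxystyrene
Product: 8 4-[(E)-2-(2,4-dimethoxyphenyl)ethenyl]-2,6-bis[(4-methoxybenzyl)oxy]benzonitrile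
Conditions: Pd(OAc)2 (3 mol %), P(o-tol)3 (6 mol %), K2CO3, DMF, 100 °C
Reagents that add atoms: none
Why: Mizoroki–Heck reaction, in which the unhindered bromide para to the nitrile adds readily to zerovalent palladium, and insertion at the terminal styrene carbon followed by syn β-hydride elimination gives the (E)-stilbene.

**Step 4**
Reactants: 9 1-bromo-3,5-dimethoxybenzene; 5 4-bromo-2,6-bis[(4-methoxybenzyl)oxy]benzonitrile
Product: 12 1-{4-bromo-2,6-bis[(4-methoxybenzyl)oxy]phenyl}-1-(3,5-dimethoxyphenyl)methanimine, via 3,5-dimethoxyphenylmagnesium bromide 10 (not isolated), via N-bromomagnesio ketimine 11 (not isolated)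
Conditions: Mg, THF, reflux; then 5, CuBr·SMe2 (5 mol %), THF, 65 °C; H2O, 0 °C
Reagents that add atoms: none
Why: Copper-catalysed Grignard addition to a nitrile stops at the N-magnesio ketimine, an aryl Grignard reagent does not exchange with the aryl bromide, and the doubly ortho-flanked N–H ketimine survives the aqueous quench and chromatography; no stereocentre.

**Step 5**
Reactants: 12 bromo ketimine; 8 stilbene nitrile
Product: 17 bis(hydrazone) {4-[hydrazono(3,5-dimethoxyphenyl)methyl]-3,5-bis(PMB-oxy)phenyl}{4-[(E)-2-(2,4-dimethoxyphenyl)ethenyl]-2,6-bis(PMB-oxy)phenyl}methanone hydrazone, via N-lithio bromo ketimine 13 (not isolated), via C,N-dilithio species 14 (not isolated), via bis(N-lithio ketimine) 15 (not isolated), via bis(ketimine) 16 (not isolated)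
Conditions: MeLi (1.0 equiv), THF, −78 → −40 °C; n-BuLi (1.05 equiv), −78 °C; 8, −78 → 0 °C; AcOH, N2H4 (1 M in THF, excess), n-BuOH, 90 °C, Ar
Reagents that add atoms: hydrazine, NN
Why: Prior N–H deprotonation keeps the aryllithium from bromine–lithium exchange alive, this unhindered aryllithium adds once to the linear nitrile of 8 (organolithium–nitrile addition), and acid-catalysed transimination with the small α-effect nucleophile hydrazine converts both C=NH groups, which exchange far more readily than the corresponding hindered ketones condense; no stereocentre, and the alkene is safe under argon.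

**Step 6 (key step)**
Reactants: 17 bis(hydrazone)
Product: 19 cis,cis-octaether (2R,3S)-3-{(2R,3S)-3-(3,5-dimethoxyphenyl)-2-(4-methoxyphenyl)-4-(PMB-oxy)-2,3-dihydro-1-benzofuran-6-yl}-6-[(E)-2-(2,4-dimethoxyphenyl)ethenyl]-2-(4-methoxyphenyl)-4-(PMB-oxy)-2,3-dihydro-1-benzofuran, via bis(diazo) compound 18 (not isolated)
Conditions: MnO2 (activated, excess), CH2Cl2, 0 °C → rt, filter; Rh2(PTAD)4 [dirhodium tetrakis((1-adamantyl)(phthalimido)acetate), 2 mol %, enantiomer chosen for the (3S) sense], CH2Cl2, 0 °C → rt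
Reagents that add atoms: none
Why: Proposed new method: each diaryldiazomethane unit loses N2 at the dirhodium carboxylate to give a weakly electrophilic donor/donor carbene that resists azine formation and cyclopropanation of the remote stilbene; each carbene inserts through a five-membered, hydride-transfer-like concerted transition state into the hydridic O–CH2–(4-MeOC6H4) bond held next to it; the two ortho PMB ethers on each core are equivalent, so no regiochemical question arises, and the two carbene sites are para across the ring B core and cannot meet; the chiral pocket sets C3 as (S) and C2 as (R), cis, independently at both sites, and a 95:5 selectivity per site gives about 99% ee for the homochiral product with a separable mixed diastereomer; the closest known reaction is the enantioselective intramolecular C–H insertion of a single diaryl rhodium carbene into a benzyl aryl ether giving cis-2,3-diaryl-2,3-dihydrobenzofurans.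

**Step 7**
Reactants: 19 cis,cis-octaether
Product: 20 target (2S,3S)-3-[(2S,3S)-3-(3,5-dihydroxyphenyl)-4-hydroxy-2-(4-hydroxyphenyl)-2,3-dihydro-1-benzofuran-6-yl]-6-[(E)-2-(2,4-dihydroxyphenyl)ethenyl]-2-(4-hydroxyphenyl)-2,3-dihydro-1-benzofuran-4-ol
Conditions: BBr3 (30 equiv), C6HMe5 (10 equiv), CH2Cl2 (2 mM), −78 °C → rt; H2O, 0 °C
Reagents that add atoms: none
Why: Lewis-acid ether cleavage removes the two PMB groups at low temperature (cations trapped by pentamethylbenzene, Friedel–Crafts scavenging) and then all methyl ethers, while reversible opening of each benzylic C2–O bond (4-oxybenzyl cation/p-quinone methide) and reclosure anti to the C3 aryl turns both (2R) centres into the thermodynamic trans (2S) centres with the (3S) centres untouched.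

**Compound list**
1 | 4-bromo-2,6-difluorobenzonitrile | N#Cc1c(F)cc(Br)cc1F | starting material
2 | 4-methoxybenzyl alcohol | COc1ccc(CO)cc1 | starting material
3 | sodium 4-methoxybenzyl oxide | [Na+].[O-]Cc1ccc(OC)cc1 | intermediate
4 | 4-bromo-2-fluoro-6-[(4-methoxybenzyl)oxy]benzonitrile | N#Cc1c(F)cc(Br)cc1OCc1ccc(OC)cc1 | intermediate
5 | 4-bromo-2,6-bis[(4-methoxybenzyl)oxy]benzonitrile | N#Cc1c(OCc2ccc(OC)cc2)cc(Br)cc1OCc1ccc(OC)cc1 | intermediate
6 | 2,4-dimethoxybenzaldehyde | COc1ccc(C=O)c(OC)c1 | starting material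
7 | 2,4-dimethoxystyrene | C=Cc1ccc(OC)cc1OC | intermediate
8 | 4-[(E)-2-(2,4-dimethoxyphenyl)ethenyl]-2,6-bis[(4-methoxybenzyl)oxy]benzonitrile | N#Cc1c(OCc2ccc(OC)cc2)cc(/C=C/c2ccc(OC)cc2OC)cc1OCc1ccc(OC)cc1 | intermediate
9 | 1-bromo-3,5-dimethoxybenzene | COc1cc(Br)cc(OC)c1 | starting material
10 | 3,5-dimethoxyphenylmagnesium bromide | COc1cc(OC)cc([Mg]Br)c1 | intermediate
11 | N-bromomagnesio derivative of ketimine 12 | COc1cc(OC)cc(C(=N[Mg]Br)c2c(OCc3ccc(OC)cc3)cc(Br)cc2OCc2ccc(OC)cc2)c1 | intermediate
12 | 1-{4-bromo-2,6-bis[(4-methoxybenzyl)oxy]phenyl}-1-(3,5-dimethoxyphenyl)methanimine | COc1cc(OC)cc(C(=N)c2c(OCc3ccc(OC)cc3)cc(Br)cc2OCc2ccc(OC)cc2)c1 | intermediate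
13 | N-lithio derivative of 12 | COc1cc(OC)cc(C(=N[Li])c2c(OCc3ccc(OC)cc3)cc(Br)cc2OCc2ccc(OC)cc2)c1 | intermediate
14 | C,N-dilithio species (aryl-Li in place of Br, N-Li) | COc1cc(OC)cc(C(=N[Li])c2c(OCc3ccc(OC)cc3)cc([Li])cc2OCc2ccc(OC)cc2)c1 | intermediate
15 | bis(N-lithio ketimine) | COc1cc(OC)cc(C(=N[Li])c2c(OCc3ccc(OC)cc3)cc(cc2OCc2ccc(OC)cc2)C(=N[Li])c2c(OCc3ccc(OC)cc3)cc(/C=C/c3ccc(OC)cc3OC)cc2OCc2ccc(OC)cc2)c1 | intermediate
16 | bis(N–H ketimine) | COc1cc(OC)cc(C(=N)c2c(OCc3ccc(OC)cc3)cc(cc2OCc2ccc(OC)cc2)C(=N)c2c(OCc3ccc(OC)cc3)cc(/C=C/c3ccc(OC)cc3OC)cc2OCc2ccc(OC)cc2)c1 | intermediate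
17 | bis(hydrazone) (C=N geometry immaterial) | COc1cc(OC)cc(C(=NN)c2c(OCc3ccc(OC)cc3)cc(cc2OCc2ccc(OC)cc2)C(=NN)c2c(OCc3ccc(OC)cc3)cc(/C=C/c3ccc(OC)cc3OC)cc2OCc2ccc(OC)cc2)c1 | intermediate
18 | bis(diaryldiazomethane) | COc1cc(OC)cc(C(=[N+]=[N-])c2c(OCc3ccc(OC)cc3)cc(cc2OCc2ccc(OC)cc2)C(=[N+]=[N-])c2c(OCc3ccc(OC)cc3)cc(/C=C/c3ccc(OC)cc3OC)cc2OCc2ccc(OC)cc2)c1 | intermediate
19 | cis,cis-octaether, (2R,3S) in ring A and (2R,3S) in ring B | COc1ccc([C@@H]2Oc3cc(/C=C/c4ccc(OC)cc4OC)cc(OCc4ccc(OC)cc4)c3[C@@H]2c2cc(OCc4ccc(OC)cc4)c3c(c2)O[C@@H](c2ccc(OC)cc2)[C@H]3c2cc(OC)cc(OC)c2)cc1 | intermediate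
20 | CNP0186204.1, (2S,3S) in both rings, (E)-alkene | Oc1ccc([C@H]2Oc3cc(/C=C/c4ccc(O)cc4O)cc(O)c3[C@@H]2c2cc(O)c3c(c2)O[C@H](c2ccc(O)cc2)[C@H]3c2cc(O)cc(O)c2)cc1 | target

**Count**
Total steps: 7. Longest linear sequence: 5 (steps 1, 3, 5, 6, 7; the branches through step 2 or step 4 are equally long).

**Steps most likely to fail, with fallbacks**

Step 6 is the riskiest. Both di-ortho-alkoxy diazo carbons must reach the rhodium centre, and slow carbene formation at either site lets azine or ketone formation take over and spoils the whole molecule. The fallback closes the rings one at a time; it sets out from 12 and comes back at 19.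
- Ketimine 12 is exchanged with hydrazine to give bromo hydrazone F1.
- MnO2 oxidises it to bromo diazo compound F2.
- Enantiopure Rh2(PTAD)4 of the required sense closes ring B alone and gives cis-(2R,3S) bromo dihydrobenzofuran F3.
- Bromine–lithium exchange (n-BuLi, THF, −78 °C) gives aryllithium F4.
- F4 adds to nitrile 8 and, after acetic acid, gives ketimine F5.
- Hydrazine converts it into hydrazone F6, and MnO2 gives diazo compound F7.
- A second insertion with the same catalyst closes ring A and gives 19.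

Step 7 is next. It asks for eight ether cleavages in the presence of PMB cations, exposes an electron-rich stilbene to HBr, and passes through a ring-opened cation that could erode C3 by a 1,2-hydride shift. The fallback separates the cation chemistry from the demethylation; it sets out from 19 and comes back at 20.
- TFA (5 vol %) and pentamethylbenzene in CH2Cl2 at 0 °C remove only the PMB groups. They also equilibrate both C2 centres and give trans,trans-diphenol hexamethyl ether F8.
- F8 is then demethylated under proton-free conditions with AlCl3 and N,N-dimethylaniline in toluene at 80 °C. The amine, not a halide, accepts the methyl groups, so no free acid meets the alkene.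

Step 5 is third. The two flanked C=NH groups of 16 may resist exchange with hydrazine at carbon. The fallback makes the N–N bonds at nitrogen instead; it sets out from 16 and comes back at 17.
- Bis(ketimine) 16 is isolated after the acetic acid quench.
- It is N-aminated with O-(diphenylphosphinyl)hydroxylamine and K2CO3 in CH2Cl2/MeCN at rt (electrophilic amination).
- The reagent attacks the exposed imine lone pair rather than the shielded carbon, so 17 forms directly and no new compound is made.

**Further compounds**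
F0 | step 5 | none | none
F1 | step 6 | [4-bromo-2,6-bis(PMB-oxy)phenyl](3,5-dimethoxyphenyl)methanone hydrazone | COc1cc(OC)cc(C(=NN)c2c(OCc3ccc(OC)cc3)cc(Br)cc2OCc2ccc(OC)cc2)c1
F2 | step 6 | [4-bromo-2,6-bis(PMB-oxy)phenyl](3,5-dimethoxyphenyl)diazomethane | COc1cc(OC)cc(C(=[N+]=[N-])c2c(OCc3ccc(OC)cc3)cc(Br)cc2OCc2ccc(OC)cc2)c1
F3 | step 6 | (2R,3S)-6-bromo-3-(3,5-dimethoxyphenyl)-2-(4-methoxyphenyl)-4-(PMB-oxy)-2,3-dihydro-1-benzofuran | Brc1cc(OCc2ccc(OC)cc2)c2c(c1)O[C@@H](c1ccc(OC)cc1)[C@H]2c1cc(OC)cc(OC)c1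
F4 | step 6 | 6-lithio analogue of F3 | [Li]c1cc(OCc2ccc(OC)cc2)c2c(c1)O[C@@H](c1ccc(OC)cc1)[C@H]2c1cc(OC)cc(OC)c1
F5 | step 6 | N–H ketimine joining C6 of the ring B dihydrobenzofuran to the ring A core | N=C(c1cc(OCc2ccc(OC)cc2)c2c(c1)O[C@@H](c1ccc(OC)cc1)[C@H]2c1cc(OC)cc(OC)c1)c1c(OCc2ccc(OC)cc2)cc(/C=C/c2ccc(OC)cc2OC)cc1OCc1ccc(OC)cc1
F6 | step 6 | hydrazone corresponding to F5 | NN=C(c1cc(OCc2ccc(OC)cc2)c2c(c1)O[C@@H](c1ccc(OC)cc1)[C@H]2c1cc(OC)cc(OC)c1)c1c(OCc2ccc(OC)cc2)cc(/C=C/c2ccc(OC)cc2OC)cc1OCc1ccc(OC)cc1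
F7 | step 6 | diazo compound corresponding to F6 | [N-]=[N+]=C(c1cc(OCc2ccc(OC)cc2)c2c(c1)O[C@@H](c1ccc(OC)cc1)[C@H]2c1cc(OC)cc(OC)c1)c1c(OCc2ccc(OC)cc2)cc(/C=C/c2ccc(OC)cc2OC)cc1OCc1ccc(OC)cc1
F8 | step 7 | trans,trans-(2S,3S,2'S,3'S) hexamethyl ether with free C4 phenols on both cores | COc1ccc([C@H]2Oc3cc(/C=C/c4ccc(OC)cc4OC)cc(O)c3[C@@H]2c2cc(O)c3c(c2)O[C@H](c2ccc(OC)cc2)[C@H]3c2cc(OC)cc(OC)c2)cc1
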